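No rate constant is given here, and the first question is whether one is needed.

common to all: starting material 0.50 M
- violet: reagent 1.2 equiv; run made earlier
- ochre: reagent 2.5 equiv; run made earlier
- dusk: reagent 1.70 equiv; time 15 h
- autumn: reagent 1.30 equiv; time 15 h
- winter: reagent 1.00 equiv; time 15 h

| run | time / h | starting material / % | mono adduct / % |
|---|---|---|---|
| violet | 1.33 | 17.5 | 17.1 |
| violet | 2.00 | 20.8 | 16.4 |
| violet | 3.00 | 20.0 | 18.3 |
| violet | 4.00 | 20.1 | 19.0 |
| violet | 6.00 | 19.5 | 18.4 |
| violet | 10.0 | 19.6 | 20.2 |
| violet | 15.0 | 20.9 | 16.4 |
| ochre | 1.33 | 0 | 2.2 |
| ochre | 2.00 | 1.3 | 0 |
| ochre | 3.00 | 0 | 1.2 |
| ochre | 4.00 | 0 | 1.9 |
| ochre | 6.00 | 0 | 0 |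
| ochre | 10.0 | 0.5 | 0 |
| ochre | 15.0 | 0.5 | 0.1 |

(standard deviation of a reading: 1 percentage point)

- what is said of released group includes idle adduct
- reactions considered so far: reagent + released group <-> idle adduct; reagent + other mono adduct -> double product + released group; starting material + reagent -> other mono adduct + released group; reagent + mono adduct -> double product + released group; starting material + reagent -> mono adduct + released group; released group -> by-product carried off

- part of the starting material that has reacted at the end, dusk
- part of the starting material that has reacted at the end, autumn
- part of the starting material that has reacted at the end, winter
- what raising the equivalents of reagent from its lowest to its highest value here does to the part of the starting material that has reacted (changes below 5 percentage points count as none) (it rises / no change / it falls)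

*Which concentration sets the order of the rates?*

[reagent]. Every substitution on the list is first order in it.

*Then you need [reagent] against time?*

No. First substitution goes as [starting material][reagent], second as [mono adduct][reagent]. In their ratio [reagent] divides out. The path of the mono adducts against the starting material then hangs on the selectivity factor s, the rate constant of the second substitution over that of the first, with both mono adducts lumped.

*Read it from violet.*

Violet's starting material stays flat, with a mean of 19.8%. I take its 1.2 equiv of reagent as spent. Each reacted starting material takes one reagent, and each double product a second one. So the mono adducts together hold 40.5%. With a the fraction left, integration gives mono total = (a^s − a)/(1 − s). One pass from a trial of 0.7 gives s = 0.705.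

*But violet's mono adduct reads 19.0%. Where is the rest?*

That is the weak spot. The rest must be other mono adduct, which nobody measured, so s stands on a balance. If reagent lay idle, the mono total would be larger. The flat readings from 1.33 h to 15.0 h show no store returning.

*What does a flask cost?*

Reagent cost = 2(1 − a) − (a^s − a)/(1 − s).

The forecast gives 96%, 84% and 71%. On raising the reagent it says: it rises. Its ground: “The final state is therefore set by stoichiometry and competition.” My cost at its winter value is 0.987 against 1.00 equiv, and at its dusk value 1.71 against 1.70 equiv. Both reckonings rest on violet, so this shows consistency and is no check.

The simulation gives 95.6%, 83.8% and 71.1%. On raising the reagent it gives: it rises, by 25 percentage points.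

    reagent + released group ⇌ idle adduct, settled at all times (K = 1.23 /M)
    reagent + other mono adduct → double product + released group (k = 20.5 /M/h)
    starting material + reagent → other mono adduct + released group (k = 16.5 /M/h)
    reagent + mono adduct → double product + released group (k = 26.9 /M/h)
    starting material + reagent → mono adduct + released group (k = 15.0 /M/h)
    released group → by-product carried off (k = 0.543 /h)

The neighbour of dusk has 0.680 equiv of reagent. Its unreacted starting material stands at 46.3%, and reaching that a costs 0.674 of reagent by the same s. The formula puts 40.0% in the mono adducts, and that flask holds 39.4%. In the neighbour, 53.7% of the starting material has reacted, and 0% of its reagent is left.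

Readings and results stem from a simulated flask for an exercise.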